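The route rests on cutting C7'–C8' and C8–C7 of the furofuran. The feature exploited is the C8–C8' bond shared by the two tetrahydrofuran rings. Both carbons are methines flanked by one CH2O carbon (C9, C9') and one aryl-bearing C–O carbon (C7 on ring A, C7' on ring B). This is the pattern left on Cα/Cβ of a butenolide after a nucleophile and an electrophile have added. In one flask a lithiated ring B dithiane, already carrying the silylated threo-glycerol chain and ring C, adds to (5S)-5-(d-menthyloxy)butenolide and the enolate captures O-TIPS vanillin. This gives two C–C bonds and trans C8'/C8 in absolute form. C7' stays at ketone level, so a late convex-face hydride makes ring B endo.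

Key step: step 11

Numbering: C7–C9 belong to the ring A (guaiacyl) half, C7'–C9' to the ring B half, and C7''–C9'' to the glycerol chain on ring C. The target is 7R,8S,7'S,8'S,7''R,8''R (ring A exo, ring B endo, threo chain). C7''/C8'' are set in step 8, C8'/C8 in step 11, C7 in step 13 and C7' in step 15.

Assumption: the aldol is taken to be unselective at C7, so 21, 22 and F4 are written as the 7R epimer for bookkeeping and both epimers are carried on together, because step 13 re-forms C7 from a planar cation. The hemiketal carbon of 25 and F4 equilibrates and is written without configuration.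

Step 1
Reactants: 1 furfural
Product: 2 5-hydroxyfuran-2(5H)-one (racemic)
Conditions: O2, visible light, rose bengal (disodium 4,5,6,7-tetrachloro-2',4',5',7'-tetraiodofluorescein, cat.), MeOH, 0–20 °C
Reagents that add atoms: dioxygen, O=O
Why: Furan photooxygenation, in which sensitised singlet oxygen adds [4+2] across C2/C5 of the furan and methanol-assisted fragmentation of the endoperoxide expels the formyl carbon as methyl formate, leaving the racemic γ-hydroxybutenolide whose labile stereocentre is fixed only in step 2.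

Step 2
Reactants: 2 5-hydroxyfuran-2(5H)-one; 3 (+)-menthol
Product: 4 (5S)-5-[(1S,2R,5S)-menthyloxy]furan-2(5H)-one
Conditions: (+)-camphor-10-sulfonic acid (cat.), toluene, reflux, Dean–Stark; crystallisation from petroleum ether, liquors re-equilibrated with the same acid and recrystallised
Reagents that add atoms: none
Why: Acid-catalysed acetalisation of the pseudo-acid gives both C5 epimers, which interconvert under the acid, and since the (5S) epimer of the (+)-menthyl series is the crystalline one, crystallisation with re-equilibration of the liquors (crystallisation-driven resolution of a labile acetal centre) should deliver 4 as a single stereoisomer.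

Step 3
Reactants: 5 vanillin
Product: 6 3-methoxy-4-(triisopropylsilyloxy)benzaldehyde (O-TIPS vanillin)
Conditions: TIPSCl, imidazole, DMF, rt
Reagents that add atoms: chlorotriisopropylsilane, CC(C)[Si](Cl)(C(C)C)C(C)C
Why: Imidazole-promoted O-silylation of a phenol, with TIPS chosen because the aryl silyl ether must withstand a lithium enolate, LiAlH4 and cold BF3·OEt2 and still leave with fluoride.

Step 4
Reactants: 7 syringaldehyde
Product: 8 3,5-dimethoxy-4-(triisopropylsilyloxy)benzaldehyde
Conditions: TIPSCl, imidazole, DMF, 40 °C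
Reagents that add atoms: chlorotriisopropylsilane, CC(C)[Si](Cl)(C(C)C)C(C)C
Why: The same phenol O-silylation, warmed gently because the hydroxyl is flanked by two methoxy groups, which in turn make this silyl ether especially robust.

Step 5
Reactants: 7 syringaldehyde
Product: 9 4-(1,3-dithian-2-yl)-2,6-dimethoxyphenol
Conditions: HS(CH2)3SH, BF3·OEt2 (cat.), CH2Cl2, 0 °C → rt
Reagents that add atoms: propane-1,3-dithiol, SCCCS
Why: Lewis-acid-catalysed thioacetalisation, chemoselective beside the free phenol, and the dithiane first masks the aldehyde through steps 6–10 and then serves as the acyl-anion equivalent of the key step.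

Step 6
Reactants: 9 4-(1,3-dithian-2-yl)-2,6-dimethoxyphenol
Product: 11 [4-(1,3-dithian-2-yl)-2,6-dimethoxyphenoxy]acetic acid, via methyl ester 10 (not isolated)
Conditions: BrCH2CO2Me, K2CO3, MeCN, reflux; then aq NaOH, MeOH, rt; 1 M HCl to pH 3
Reagents that add atoms: methyl bromoacetate, COC(=O)CBr; sodium hydroxide, [Na+].[OH-]
Why: Williamson etherification of the hindered phenoxide by an unhindered α-bromo ester followed by saponification in the same flask, the thioacetal being inert to base.

Step 7
Reactants: 11 [4-(1,3-dithian-2-yl)-2,6-dimethoxyphenoxy]acetic acid; 12 (S)-4-benzyloxazolidin-2-one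
Product: 14 (S)-4-benzyl-3-{[4-(1,3-dithian-2-yl)-2,6-dimethoxyphenoxy]acetyl}oxazolidin-2-one, via mixed pivalic anhydride 13 (not isolated)
Conditions: PivCl, Et3N, THF, −20 °C; then LiCl, 12, −20 °C → rt
Reagents that add atoms: none
Why: Mixed-anhydride N-acylation of an oxazolidinone (Et3N/LiCl variant), in which the auxiliary attacks the less hindered aryloxyacetyl carbonyl of 13 and no stereocentre is touched.

Step 8
Reactants: 14 N-(aryloxyacetyl)oxazolidinone; 8 3,5-dimethoxy-4-(triisopropylsilyloxy)benzaldehyde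
Product: 16 syn aldol imide (2S 3R), via boron enolate 15 (not isolated)
Conditions: Bu2BOTf, Et3N, CH2Cl2, −78 → 0 °C; 8, −78 → 0 °C; pH 7 buffer/MeOH work-up without peroxide (thioacetal present)
Reagents that add atoms: none
Why: Evans boron syn aldol in its glycolate form, where the Z boron enolate 15 reacts through a Zimmerman–Traxler chair on the face remote from the benzyl group of the (S)-auxiliary, setting C8'' and C7'' together as the syn (threo) pair in the 7''R,8''R sense (C8'' reads S in the imide only because of CIP priorities).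

Step 9
Reactants: 16 syn aldol imide
Product: 17 (1R,2R)-2-[4-(1,3-dithian-2-yl)-2,6-dimethoxyphenoxy]-1-[3,5-dimethoxy-4-(triisopropylsilyloxy)phenyl]propane-1,3-diol
Conditions: LiBH4, MeOH (2 equiv), THF, 0 °C
Reagents that add atoms: none
Why: Reductive removal of the oxazolidinone with borohydride turns the imide carbonyl into the C9'' carbinol without touching C7''/C8'' and returns the auxiliary.

Step 10
Reactants: 17 threo diol
Product: 18 ring B dithiane with 7''-O-TBS, 9''-O-TBS and ring C O-TIPS (7''R,8''R)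
Conditions: TBSOTf, 2,6-lutidine, CH2Cl2, 0 °C
Reagents that add atoms: tert-butyldimethylsilyl triflate, CC(C)(C)[Si](C)(C)OS(=O)(=O)C(F)(F)F
Why: Silyl triflate/lutidine silylation caps the primary and the hindered benzylic hydroxyl in one operation and removes every acidic proton before the carbanion chemistry.

Step 11
Reactants: 18 ring B dithiane; 4 (5S)-5-(d-menthyloxy)furan-2(5H)-one; 6 O-TIPS vanillin
Product: 21 trans-disubstituted menthyloxy lactone (3R 4S 5S; C7' dithiane on C8'; C7 carbinol on C8), via lithiated dithiane 19 (not isolated), via lithium lactone enolate 20 (not isolated)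
Conditions: n-BuLi (1.05 equiv), THF, −78 → −20 °C; 4 (1.0 equiv), −78 °C; 6 (1.2 equiv), −78 °C; AcOH/THF quench at −78 °C
Reagents that add atoms: none
Why: n-BuLi removes the C7' proton of 18, the sulfur- and aryl-stabilised carbanion 19 adds in Michael fashion to Cβ of 4, and the lithium enolate 20 is intercepted at Cα by aldehyde 6 in an aldol addition, so C7'–C8' and C8–C7 arise in one flask. The closest known reaction type is the tandem conjugate addition–aldol of lithiated 2-aryl-1,3-dithianes to 5-alkoxybutenolides, established for butyrolactone and furofuran lignans. No ring is closed. C8' is set by the acetal carbon C9', whose menthyloxy group blocks one face so that 19 enters anti to it; C8 is set by the bulky new C8' substituent, which sends the aldehyde to the opposite face and gives the trans lactone; C7 is only loosely governed by the lithium-chelated aldol transition state and is not relied on. The step needs 1,4- over 1,2-addition, secured by the soft, hindered, delocalised carbanion and the open β-carbon, and it needs the enolate to meet 6 rather than a second molecule of 4, secured by equimolar 4 and the order of addition. All hydroxyls of 18 and 6 are silylated so no proton source competes, and the cold acetic acid quench forestalls retro-aldol.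

Step 12
Reactants: 21 menthyloxy lactone
Product: 22 triol (C7–OH, C9–OH, C9'–OH; C7' dithiane; 8S,8'S)
Conditions: LiAlH4, THF, 0 °C → rt; Na2SO4·10H2O work-up
Reagents that add atoms: none
Why: Hydride reduction of the lactone opens the ring and unmasks the acetal carbon as a hemiacetal alkoxide that sheds menthoxide, and the aldehyde is reduced at once, so C9 and C9' both end as CH2OH with C8/C8' untouched while the dithiane and silyl ethers are inert.

Step 13
Reactants: 22 triol
Product: 23 2,3,4-trisubstituted tetrahydrofuran (ring C7–O–C9'–C8'–C8; ring A trans to the C8 hydroxymethyl; dithiane arm cis to it)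
Conditions: (+)-camphor-10-sulfonic acid (10–20 mol %), CH2Cl2, 0 °C → rt
Reagents that add atoms: none
Why: Acid-catalysed SN1 cyclodehydration, in which only the ring A benzylic carbinol ionises (para-silyloxy-stabilised cation), the C9' hydroxyl captures it in a five-membered closure (the C9 hydroxyl could only give an oxetane), and reversible closure places ring A trans to the C8 hydroxymethyl group, setting 7R from either C7 epimer.

Step 14
Reactants: 23 tetrahydrofuran dithiane
Product: 25 cis-fused bicyclic hemiketal (C7' bears OH and ring B), via hydroxy ketone 24 (not isolated)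
Conditions: MeI, CaCO3, MeCN/H2O 9:1, 40 °C
Reagents that add atoms: water, O
Why: Alkylative thioacetal hydrolysis, where S-methylation makes sulfur a leaving group, water delivers the ketone under CaCO3 buffering that spares the silyl ethers and the α-stereocentre C8', and the cis C9 hydroxyl adds to the carbonyl (ring–chain tautomerism) to give the bicyclic hemiketal.

Step 15
Reactants: 25 bicyclic hemiketal
Product: 26 fully silylated target (ring A exo, ring B endo)
Conditions: Et3SiH, BF3·OEt2, CH2Cl2, −78 °C; Et3N then aq NaHCO3 added at −78 °C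
Reagents that add atoms: none
Why: Ionic reduction of a hemiketal (silane/Lewis acid), where BF3 ionises the tertiary, aryl- and oxygen-stabilised C7' position far faster than any other C–O bond at −78 °C and Et3SiH attacks the oxocarbenium ion from the convex face of the cis-fused bicycle, so H7' ends exo and ring B endo (7'S).

Step 16
Reactants: 26 fully silylated target
Product: 27 CNP0317965.1
Conditions: Bu4NF, AcOH, THF, 0 °C → rt
Reagents that add atoms: none
Why: Fluoride-induced global desilylation removes both aryl TIPS and both alkyl TBS groups, the acetic acid buffer keeps the phenoxides from triggering base chemistry at the benzylic positions, and no stereocentre is affected.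

Compound list
1 | furfural | O=Cc1ccco1 | starting material
2 | 5-hydroxyfuran-2(5H)-one (racemic) | O=C1C=CC(O)O1 | intermediate
3 | (+)-menthol, (1S,2R,5S) | CC(C)[C@H]1CC[C@H](C)C[C@@H]1O | starting material
4 | (5S)-5-[(1S,2R,5S)-menthyloxy]furan-2(5H)-one | O=C1O[C@H](O[C@H]2C[C@@H](C)CC[C@@H]2C(C)C)C=C1 | intermediate
5 | vanillin | COc1cc(C=O)ccc1O | starting material
6 | 3-methoxy-4-(triisopropylsilyloxy)benzaldehyde | COc1cc(C=O)ccc1O[Si](C(C)C)(C(C)C)C(C)C | intermediate
7 | syringaldehyde | COc1cc(C=O)cc(OC)c1O | starting material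
8 | 3,5-dimethoxy-4-(triisopropylsilyloxy)benzaldehyde | COc1cc(C=O)cc(OC)c1O[Si](C(C)C)(C(C)C)C(C)C | intermediate
9 | 4-(1,3-dithian-2-yl)-2,6-dimethoxyphenol | COc1cc(C2SCCCS2)cc(OC)c1O | intermediate
10 | methyl [4-(1,3-dithian-2-yl)-2,6-dimethoxyphenoxy]acetate | COC(=O)COc1c(OC)cc(C2SCCCS2)cc1OC | intermediate
11 | [4-(1,3-dithian-2-yl)-2,6-dimethoxyphenoxy]acetic acid | OC(=O)COc1c(OC)cc(C2SCCCS2)cc1OC | intermediate
12 | (S)-4-benzyloxazolidin-2-one | O=C1N[C@@H](Cc2ccccc2)CO1 | starting material
13 | mixed anhydride of 11 with pivalic acid | CC(C)(C)C(=O)OC(=O)COc1c(OC)cc(C2SCCCS2)cc1OC | intermediate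
14 | (S)-4-benzyl-3-{[4-(1,3-dithian-2-yl)-2,6-dimethoxyphenoxy]acetyl}oxazolidin-2-one | COc1cc(C2SCCCS2)cc(OC)c1OCC(=O)N1[C@@H](Cc2ccccc2)COC1=O | intermediate
15 | (Z)-dibutylboron enolate of 14 (aryloxy cis to O–B) | COc1cc(C2SCCCS2)cc(OC)c1O/C=C(\OB(CCCC)CCCC)N1[C@@H](Cc2ccccc2)COC1=O | intermediate
16 | (S)-4-benzyl-3-{(2S,3R)-2-[4-(1,3-dithian-2-yl)-2,6-dimethoxyphenoxy]-3-hydroxy-3-[3,5-dimethoxy-4-(triisopropylsilyloxy)phenyl]propanoyl}oxazolidin-2-one | COc1cc(C2SCCCS2)cc(OC)c1O[C@H](C(=O)N1[C@@H](Cc2ccccc2)COC1=O)[C@H](O)c1cc(OC)c(O[Si](C(C)C)(C(C)C)C(C)C)c(OC)c1 | intermediate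
17 | (1R,2R)-2-[4-(1,3-dithian-2-yl)-2,6-dimethoxyphenoxy]-1-[3,5-dimethoxy-4-(triisopropylsilyloxy)phenyl]propane-1,3-diol (threo) | COc1cc(C2SCCCS2)cc(OC)c1O[C@H](CO)[C@H](O)c1cc(OC)c(O[Si](C(C)C)(C(C)C)C(C)C)c(OC)c1 | intermediate
18 | bis-TBS ether of 17 (ring B 1,3-dithiane; 7''R,8''R) | COc1cc(C2SCCCS2)cc(OC)c1O[C@H](CO[Si](C)(C)C(C)(C)C)[C@H](O[Si](C)(C)C(C)(C)C)c1cc(OC)c(O[Si](C(C)C)(C(C)C)C(C)C)c(OC)c1 | intermediate
19 | 2-lithio derivative of 18 (Li on C7') | COc1cc(C2([Li])SCCCS2)cc(OC)c1O[C@H](CO[Si](C)(C)C(C)(C)C)[C@H](O[Si](C)(C)C(C)(C)C)c1cc(OC)c(O[Si](C(C)C)(C(C)C)C(C)C)c(OC)c1 | intermediate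
20 | lithium enolate of the conjugate adduct (dithianyl group on C8' anti to menthyloxy) | [Li]OC1=C[C@H](C2(SCCCS2)c2cc(OC)c(O[C@H](CO[Si](C)(C)C(C)(C)C)[C@H](O[Si](C)(C)C(C)(C)C)c3cc(OC)c(O[Si](C(C)C)(C(C)C)C(C)C)c(OC)c3)c(OC)c2)[C@@H](O[C@H]2C[C@@H](C)CC[C@@H]2C(C)C)O1 | intermediate
21 | (3R,4S,5S)-5-(d-menthyloxy)dihydrofuran-2(3H)-one with the 2-(ring B aryl)-1,3-dithian-2-yl group at C4 (C8') and, trans to it, the (R)-hydroxy[3-methoxy-4-(triisopropylsilyloxy)phenyl]methyl group at C3 (C8) | O=C1O[C@H](O[C@H]2C[C@@H](C)CC[C@@H]2C(C)C)[C@@H](C2(SCCCS2)c2cc(OC)c(O[C@H](CO[Si](C)(C)C(C)(C)C)[C@H](O[Si](C)(C)C(C)(C)C)c3cc(OC)c(O[Si](C(C)C)(C(C)C)C(C)C)c(OC)c3)c(OC)c2)[C@@H]1[C@@H](O)c1ccc(O[Si](C(C)C)(C(C)C)C(C)C)c(OC)c1 | intermediate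
22 | acyclic triol (8S,8'S): C7 carbinol, C9 and C9' CH2OH, C7' dithiane | OC[C@@H](C1(SCCCS1)c1cc(OC)c(O[C@H](CO[Si](C)(C)C(C)(C)C)[C@H](O[Si](C)(C)C(C)(C)C)c2cc(OC)c(O[Si](C(C)C)(C(C)C)C(C)C)c(OC)c2)c(OC)c1)[C@@H](CO)[C@@H](O)c1ccc(O[Si](C(C)C)(C(C)C)C(C)C)c(OC)c1 | intermediate
23 | tetrahydrofuran (7R,8S,8'S): ring A at C7, CH2OH at C8 (trans to ring A), 2-aryl-1,3-dithian-2-yl at C8' (cis to CH2OH) | COc1cc([C@@H]2OC[C@@H](C3(SCCCS3)c3cc(OC)c(O[C@H](CO[Si](C)(C)C(C)(C)C)[C@H](O[Si](C)(C)C(C)(C)C)c4cc(OC)c(O[Si](C(C)C)(C(C)C)C(C)C)c(OC)c4)c(OC)c3)[C@H]2CO)ccc1O[Si](C(C)C)(C(C)C)C(C)C | intermediate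
24 | hydroxy ketone (C7' aryl ketone on C8', free C9–OH) | COc1cc([C@@H]2OC[C@@H](C(=O)c3cc(OC)c(O[C@H](CO[Si](C)(C)C(C)(C)C)[C@H](O[Si](C)(C)C(C)(C)C)c4cc(OC)c(O[Si](C(C)C)(C(C)C)C(C)C)c(OC)c4)c(OC)c3)[C@H]2CO)ccc1O[Si](C(C)C)(C(C)C)C(C)C | intermediate
25 | cis-fused 3,7-dioxabicyclo[3.3.0]octane hemiketal (OH and ring B on C7') | COc1cc([C@@H]2OC[C@@H]3[C@H]2COC3(O)c2cc(OC)c(O[C@H](CO[Si](C)(C)C(C)(C)C)[C@H](O[Si](C)(C)C(C)(C)C)c3cc(OC)c(O[Si](C(C)C)(C(C)C)C(C)C)c(OC)c3)c(OC)c2)ccc1O[Si](C(C)C)(C(C)C)C(C)C | intermediate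
26 | tetrasilyl ether of the target (7R,8S,7'S,8'S,7''R,8''R) | COc1cc([C@@H]2OC[C@@H]3[C@H]2CO[C@@H]3c2cc(OC)c(O[C@H](CO[Si](C)(C)C(C)(C)C)[C@H](O[Si](C)(C)C(C)(C)C)c3cc(OC)c(O[Si](C(C)C)(C(C)C)C(C)C)c(OC)c3)c(OC)c2)ccc1O[Si](C(C)C)(C(C)C)C(C)C | intermediate
27 | CNP0317965.1 | COc1cc([C@@H]2OC[C@@H]3[C@H]2CO[C@@H]3c2cc(OC)c(O[C@H](CO)[C@H](O)c3cc(OC)c(O)c(OC)c3)c(OC)c2)ccc1O | target

Total step count: 16. Longest linear sequence: 12 steps (7 → 9 → 11 → 14 → 16 → 17 → 18 → 21 → 22 → 23 → 25 → 26 → 27).

Steps most likely to fail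

Step 11.
- **What may go wrong:** The basic carbanion may take the acetal proton of the butenolide instead of adding. It may also attack the carbonyl. The enolate may be trapped incompletely, or the aldol may reverse during the quench.
- **Fallback:** It sets out from 18 and 4 and comes back at 21, and it separates the two bond formations. The carbanion 19 is added to 4 as before, but the enolate is protonated cold and the trans β-substituted menthyloxy lactone F1 is isolated and purified. Its enolate is then regenerated with LiN(iPr)2 in THF at −78 °C and treated with 6 in a separate directed aldol addition. The C8' substituent again directs the aldehyde to the opposite face, giving 21.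

Step 15.
- **What may go wrong:** Lewis-acid-induced reopening and epimerisation at C7' may erode the endo selectivity. The other benzylic C–O bonds (C7, C7'') may ionise and then be over-reduced by the silane.
- **Fallback:** It sets out from 25 and comes back at 26. It replaces the substrate-controlled ionic reduction by a reagent-controlled carbonyl reduction and a base-induced closure, with no Lewis acid present.
  - TsCl in pyridine at 0 °C sulfonylates the primary C9 hydroxyl of the open tautomer and drains the ring–chain equilibrium to the keto tosylate F2.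
  - Corey–Bakshi–Shibata reduction should give the 7'S hydroxy tosylate F3. It uses BH3·SMe2 and the appropriate enantiomer of 2-methyl-CBS-oxazaborolidine [1-methyl-3,3-diphenyltetrahydro-1H,3H-pyrrolo[1,2-c][1,3,2]oxazaborole], with ring B acting as the large group.
  - NaH in THF then closes C7'–O–C9 by intramolecular Williamson displacement at the primary carbon. This leaves the C7' configuration untouched and gives 26.

Step 13.
- **What may go wrong:** Ring B may intercept the C7 cation in a Friedel–Crafts closure, or a dithiane sulfur may capture it. The primary silyl ether may also be lost under acid if long reaction times are needed.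
- **Fallback:** It sets out from 22 and comes back at 25 by inverting the order of unmasking and ring closure.
  - MeI/CaCO3 in aqueous MeCN is applied to the triol first, and the ketone rests as the monocyclic C7'–O–C9 hemiketal F4.
  - Ring B then sits on a ketone-level carbon free of sulfur and is a much poorer internal nucleophile.
  - The same catalytic camphorsulfonic acid in CH2Cl2 ionises C7, and the C9' hydroxyl closes the second ring to give 25 directly.

Further compounds
F1 | step 11 | (4S,5S)-5-(d-menthyloxy)-4-[2-(ring B aryl)-1,3-dithian-2-yl]dihydrofuran-2(3H)-one (conjugate adduct, C8 unsubstituted) | O=C1O[C@H](O[C@H]2C[C@@H](C)CC[C@@H]2C(C)C)[C@@H](C2(SCCCS2)c2cc(OC)c(O[C@H](CO[Si](C)(C)C(C)(C)C)[C@H](O[Si](C)(C)C(C)(C)C)c3cc(OC)c(O[Si](C(C)C)(C(C)C)C(C)C)c(OC)c3)c(OC)c2)C1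
F2 | step 15 | keto tosylate (C9 O-tosylate of 24) | COc1cc([C@@H]2OC[C@@H](C(=O)c3cc(OC)c(O[C@H](CO[Si](C)(C)C(C)(C)C)[C@H](O[Si](C)(C)C(C)(C)C)c4cc(OC)c(O[Si](C(C)C)(C(C)C)C(C)C)c(OC)c4)c(OC)c3)[C@H]2COS(=O)(=O)c2ccc(C)cc2)ccc1O[Si](C(C)C)(C(C)C)C(C)C
F3 | step 15 | 7'S hydroxy tosylate | COc1cc([C@@H]2OC[C@@H]([C@H](O)c3cc(OC)c(O[C@H](CO[Si](C)(C)C(C)(C)C)[C@H](O[Si](C)(C)C(C)(C)C)c4cc(OC)c(O[Si](C(C)C)(C(C)C)C(C)C)c(OC)c4)c(OC)c3)[C@H]2COS(=O)(=O)c2ccc(C)cc2)ccc1O[Si](C(C)C)(C(C)C)C(C)C
F4 | step 13 | monocyclic hemiketal (ring C7'–O–C9–C8–C8') with free C7 carbinol and C9' CH2OH | OC[C@@H]1[C@H]([C@@H](O)c2ccc(O[Si](C(C)C)(C(C)C)C(C)C)c(OC)c2)COC1(O)c1cc(OC)c(O[C@H](CO[Si](C)(C)C(C)(C)C)[C@H](O[Si](C)(C)C(C)(C)C)c2cc(OC)c(O[Si](C(C)C)(C(C)C)C(C)C)c(OC)c2)c(OC)c1
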